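Ja is the substrate I follow through the flasks set out here, and Jc is the product wanted from it.

    Ja ⇌ Jb (K1 = 0.0046, k1 = 0.062 s⁻¹, Ea1 = 75.0 kJ mol⁻¹, ΔH1 = −8.00 kJ mol⁻¹)
    2 Jb → Je (k2 = 1600 M⁻¹ s⁻¹, Ea2 = 42.0 kJ mol⁻¹)
    Ja → Jc (k3 = 0.40 s⁻¹, Ea3 = 68.0 kJ mol⁻¹)
    Ja + Jf → Jg (k4 = 250 M⁻¹ s⁻¹, Ea4 = 47.0 kJ mol⁻¹)
    Jb → Jd (k5 = 1.4 s⁻¹, Ea5 = 60.0 kJ mol⁻¹)
    Jc ⇌ Jd (K6 = 0.49, k6 = 0.060 s⁻¹, Ea6 = 77.0 kJ mol⁻¹, ΔH6 = −31.0 kJ mol⁻¹)
    (constants at 25 °C)

common to all: Ja 0.0010 M; Jb 0.100 mM; Jf 0.500 mM; time 15 s

| flask | temperature | remark |
|---|---|---|
| red | 10 °C |  |
| amber | 25 °C |  |
| grey | −5 °C |  |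
| ochre |  | at 25 °C until 5.0 s, from then on at −5 °C |

- percent here means Ja units held: one Je counts as two
- for a step with 2 of a species take k times the square, and two of it per event
- at 25 °C the constants are as listed, elsewhere as the activation energies and enthalpies make them
- in a conversion Jb counts as not yet reacted

- the flask that comes out highest in amount of Jc, in percent of the Ja and Jb together charged, or "all alike" when all lie within 1.5 percentage points (red / amber / grey / ochre / all alike)
- Jc at the end, in percent of the Ja and Jb together charged, red
- Jc at the end, in percent of the Ja and Jb together charged, amber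
- Jc at the end, in percent of the Ja and Jb together charged, grey
- Jc at the end, in percent of the Ja and Jb together charged, ochre

I turn the question round and ask what would have to be true for amber to beat ochre. Ochre trades two things at its switch: Ja still unreacted then, which I call stranded, goes to Jc slower by the factor 22 in the cold, while the leak of Jc to Jd slows as well. So I count lifetimes. Holding Jf at its charge makes the trap pseudo-first-order, and Ja then has a loss constant equal to the Jc constant plus the trap constant times Jf. Multiplied by the hot time, this gives 2.62, the hot count of Ja lifetimes. The fraction of Ja stranded at the switch is therefore 7.24%, and the Jc making holds a share 76.2% of the count.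

Amber's further hot time holds 1.82 lifetimes of the relaxation between Jc and Jd, whose constant is the forward one plus the return one, so a portion of pure Jc would lose a fraction 27.6% of itself in that time. The activation energy of the leak is higher than that of the Jc making, so the cold slows the leak by more than the factor 22 it costs the making. The Jc share stands on both sides of the trade, so for amber to win in this rough count the stranded fraction would have to exceed that loss taken on the Ja already reacted, and here the loss is larger by a factor of 3.54. Grey's Jc making gets 0.279 lifetimes, so grey stays low. I commit to ochre above amber and grey, and I do not reckon red or the final Jc percentages.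

The forecast names ochre, with red 55%, amber 57%, grey 21.3% and ochre 61%, because the cold switch “freezes Jc near its peak before it can relax toward Jd”.

The simulation gives ochre, with red 54.8%, amber 56.8%, grey 21.0% and ochre 62.2%.

The forecast and my ordering both stand. Amber's Jc falls short of the full charge mainly through the loss of Jc to Jd, both ways: with that step removed, amber ends at 78.8% instead of 56.8%. At ochre's switch, Ja reads 8.38% of the joint charge, against 6.59% from my count, which held Jf at its charge while ochre has 61.0% of it then. In a neighbour of ochre charged with 3.0 × 10⁻⁴ M of Jf, the count falls to 2.38, which gives a stranded fraction of 9.26% of the Ja at the switch and raises the Jc share to 84.2%. The computed neighbour keeps 8.7% of its Ja at the end against ochre's 7.0%, and ends with Jc at 66.7%.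

The numbers of this flask were set for the occasion.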